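All runs come from a simulation with constants of no real substance, and the scatter is random.

The trap with flasks like these is to take equal end readings as proof that nothing acts, without asking how large an effect of Spx7 the scatter could still hide. Sbt was fed at a steady rate into a stirred flask already holding Spx7, and Spx3 was read as a percentage of the whole Sbt charge.

| setting | blue | grey | teal | dusk | autumn | noon | midnight |
|---|---|---|---|---|---|---|---|
| Sbt | 20 mM (fed, over 15 h) | 20 mM (fed, over 15 h) | 20 mM (fed, over 15 h) | 20 mM (fed, over 15 h) | 20 mM (fed, over 15 h) | 20 mM (fed, over 15 h) | 20 mM (fed, over 15 h) |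
| Spx7 | 2.5 mM | 8.5 mM | 29 mM | 3.00 mM | 6.00 mM | 12.0 mM | 25.0 mM |
| remark | run made earlier | run made earlier | run made earlier |  |  |  |  |
| time |  |  |  | 20 h | 20 h | 20 h | 20 h |

- blue (time / h: Spx3 / %): 1.50: 0.4; 3.00: 0.4; 6.00: 0; 10.0: 1.5; 20.0: 7.8
- grey (time / h: Spx3 / %): 2.00: 0.6; 5.00: 0; 10.0: 0.7; 15.0: 3.5; 20.0: 8.2
- teal (time / h: Spx3 / %): 1.50: 0.3; 3.00: 0; 6.00: 0.1; 10.0: 1.9; 20.0: 7.8

(standard deviation of a reading: 0.5 percentage points)

* amount of Spx3 at the end, in percent of the Sbt charged for dusk, autumn, noon, midnight, in this order
* how that number moves from the first to the last of them (rises, then falls / hardly changes / falls all the way / falls, then rises / rises all the way)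

- the numbers in the tables scatter with a standard deviation of 0.5 percentage points
- percentages count the whole charge, also what has not yet gone in
- "hardly changes" means that all values lie within two and a half points (for a concentration: within two and a half percent of the largest)

I reckoned with the rate. At the start it could not be read, for the grey run stood at 0% after 5.00 h, within the scatter of 0.5 percentage points, and it climbed later, to 8.2% after 20.0 h. Since an end reading is the rate summed over the run, I compared end readings to see whether Spx7 slowed that rate. Teal against blue gave 0 for what I called the Spx7 order, the logarithm of the ratio of two end readings divided by the logarithm of the ratio of their Spx7 charges, so that an order of zero (the usual zero-order case) means the end reading does not move with Spx7; this reading carried a standard deviation of 0.0370. At that order I reckoned a factor of 1.00 on the rate for each doubling of Spx7, and an accumulated factor of 1.00 from dusk to midnight. One standard deviation of the order amounted to a swing of 0.61 points over that range. I committed to the mean of the three end readings, 7.93%, in each new flask.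

The forecast gave 7.9% for dusk and 7.9% for midnight, with autumn and noon the same, and the shape "hardly changes", on its reading of “Spx7 apparently having no kinetic effect (zero order) in this range”.

Dusk gave 8.04% and midnight 8.04%, so the shape was "hardly changes" and the Spx7 order of this pair was 0. For autumn and noon, the order 0 gave a factor of 1.00, and they stood at 8.04% and 8.04%.

Spx7 + Spx5 → Spx7.Spx5 (k = 0.570 M⁻¹ min⁻¹); Spx → Spx2 (k = 0.00370 min⁻¹); Spx → Spx4 (k = 2.40 × 10⁻⁴ min⁻¹); Sbt → Spx (k = 0.00150 min⁻¹); Spx4 ⇌ Spx5 (K = 0.760, k = 0.00220 min⁻¹); Spx5 ⇌ Spx6 (K = 1.00, k = 0.00120 min⁻¹); Spx2 → Spx3 (k = 5.10 × 10⁻⁴ min⁻¹); Spx4 → Sdp (k = 0.00190 min⁻¹) After 12.3 h in dusk, Spx was turning into Spx2 at 15 times the rate at which it turned into Spx4, and Spx7 reacts with Spx5, which lies behind Spx4. After 20.0 h, the dusk flask held Spx5 at 0.383% of the Sbt charged and Spx2 at 37.7%.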